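## Retrosynthetic overview

1. The target comes from C7‑acylation of a bicyclic vinylogous amide that carries 2‑(methoxymethyl)pyrrolidine at C8, followed by exchange of the amine for OH; the side chain is 3‑phenylpropanoyl chloride.
2. The bicyclic core comes from one thermal operation on a 4‑alkenyl‑4‑hydroxycyclobutenone plus 3‑methylbut‑2‑enal: 4π opening/6π closure builds the carbocycle and the quaternary carbon, then a boronate‑templated condensation/oxa‑6π closure builds the pyran.
3. The cyclobutenone comes from an (E)‑alkenyllithium and a 3‑aminocyclobutenedione (diisopropyl squarate → 3‑isopropoxycyclobutenedione → amine exchange).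
4. The alkenyllithium comes from an (E)‑vinyl iodide, made by carboalumination of 5‑methylhex‑4‑en‑1‑yne (prenyl bromide + ethynyl Grignard).
5. Ring order: carbocycle first, pyran second, both in the same flask; the phenyl ring is bought. The stereocentre arises in the 6π closure under auxiliary bias, and the epimers are separated as diastereomers.

The enantiomer of the auxiliary that favours the (5S) epimer in step 6 is fixed in a first screen; whatever the ratio, the two C5 epimers are diastereomers and the (5S) one is isolated by chromatography.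

## Route

Step 1
Reactants: 1 diisopropyl squarate (3,4-diisopropoxycyclobut-3-ene-1,2-dione)
Product: 3 3-isopropoxycyclobut-3-ene-1,2-dione, via hydroxycyclobutenone 2 (not isolated)
Conditions: LiAlH(OtBu)3, THF, −78 → −20 °C; then 6 M aq. HCl, CH2Cl2, 0 °C → rt
Reagents that add atoms: water, O
Why: Mono‑reduction of one squarate carbonyl followed by acid‑promoted allylic transposition with loss of isopropanol (the squarate‑to‑semisquarate conversion) leaves a vinylic C–H at the carbon that later takes the acyl group, and no stereocentre survives.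

Step 2
Reactants: 3 3-isopropoxycyclobut-3-ene-1,2-dione; 4 2-(methoxymethyl)pyrrolidine (enantiomer chosen for the 5S configuration of 16)
Product: 5 3-[2-(methoxymethyl)pyrrolidin-1-yl]cyclobut-3-ene-1,2-dione
Conditions: CH2Cl2, 0 °C → rt
Reagents that add atoms: none
Why: Addition–elimination of the secondary amine at the alkoxy‑bearing carbon (vinylogous acyl substitution, as in squarate aminolysis) gives the vinylogous amide, and the auxiliary stereocentre is not touched.

Step 3
Reactants: 6 1-bromo-3-methylbut-2-ene (prenyl bromide)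
Product: 7 5-methylhex-4-en-1-yne
Conditions: HC≡CMgBr (2.5 equiv), CuCl (5 mol %), THF, 0 → 45 °C
Reagents that add atoms: ethynylmagnesium bromide, C#C[Mg]Br
Why: CuCl‑catalysed SN2 coupling of an alkynyl Grignard reagent with a primary allylic bromide gives the skipped enyne, and the excess of acetylide suppresses double alkylation.

Step 4
Reactants: 7 5-methylhex-4-en-1-yne
Product: 9 (1E)-1-iodo-2,5-dimethylhexa-1,4-diene, via alkenylalane 8 (not isolated)
Conditions: AlMe3 (2 equiv), Cp2ZrCl2 (0.25 equiv), CH2Cl2, 0 °C → rt; then I2, THF, −30 → 0 °C; aq. NaHCO3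
Reagents that add atoms: trimethylaluminium, C[Al](C)C; iodine, II
Why: Negishi Cp2ZrCl2‑catalysed syn‑carboalumination puts methyl on the internal alkyne carbon with aluminium cis to it, and iodinolysis with retention fixes the E trisubstituted alkene while the trisubstituted prenyl alkene stays inert.

Step 5
Reactants: 9 (1E)-1-iodo-2,5-dimethylhexa-1,4-diene; 5 3-[2-(methoxymethyl)pyrrolidin-1-yl]cyclobut-3-ene-1,2-dione
Product: 11 4-[(1E)-2,5-dimethylhexa-1,4-dien-1-yl]-4-hydroxy-3-[2-(methoxymethyl)pyrrolidin-1-yl]cyclobut-2-en-1-one, via alkenyllithium 10 (not isolated)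
Conditions: t-BuLi (2.05 equiv), Et2O, −78 °C; then 5, THF, −78 °C; aq. NH4Cl
Reagents that add atoms: none
Why: Iodine–lithium exchange with retention, then 1,2‑addition to the ketone‑like carbonyl next to the amino‑bearing carbon (the other carbonyl is deactivated as a vinylogous amide), follows the regiochemistry known for organolithium additions to 3‑heteroatom‑substituted cyclobutenediones; the carbinol stereocentre forms as a mixture and is erased in step 6.

Step 6
Reactants: 11 4-[(1E)-2,5-dimethylhexa-1,4-dien-1-yl]-4-hydroxy-3-[2-(methoxymethyl)pyrrolidin-1-yl]cyclobut-2-en-1-one; 12 3-methylbut-2-enal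
Product: 16 (5S)-8-[2-(methoxymethyl)pyrrolidin-1-yl]-2,2,5-trimethyl-5-(3-methylbut-2-en-1-yl)-2H-chromen-6(5H)-one, via dienylketene 13 (not isolated), via aminocyclohexenedione 14 (not isolated), via oxatriene 15 (not isolated)
Conditions: 12 (3 equiv), PhB(OH)2 (1.1 equiv), p-xylene, 138 °C, Dean–Stark; then SiO2 chromatography (removal of the 5R epimer)
Reagents that add atoms: none
Why: Proposed new method: thermal 4π opening of the cyclobutenone (hydroxyl outward) gives dienylketene 13, whose disrotatory 6π closure onto the trisubstituted alkene builds the carbocycle and the quaternary stereocentre (Moore rearrangement of 4‑alkenyl‑4‑hydroxycyclobutenones), and the resulting dienol/ketone 14 is condensed at its only enolisable carbon with the enal through a phenylboronate template to oxatriene 15, which closes by oxa‑6π electrocyclisation to the pyran (the phenol–enal 2H‑chromene annulation transferred to a dienol); the helical sense of the 6π step, and so C5, is biased by the chiral amine on the central triene carbon as this auxiliary biases cycloadditions of 2‑aminodienes, and because the two C5 epimers are diastereomers the (5S) one is obtained pure by chromatography.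

Step 7
Reactants: 16 (5S)-8-[2-(methoxymethyl)pyrrolidin-1-yl]-2,2,5-trimethyl-5-(3-methylbut-2-en-1-yl)-2H-chromen-6(5H)-one; 17 3-phenylpropanoyl chloride
Product: 19 (5S)-8-hydroxy-2,2,5-trimethyl-5-(3-methylbut-2-en-1-yl)-7-(3-phenylpropanoyl)-2H-chromen-6(5H)-one, via C-acyl enaminone 18 (not isolated)
Conditions: 17 (1.2 equiv), pyridine, CH2Cl2, 0 °C → rt; then 1 M aq. HCl, THF, rt
Reagents that add atoms: water, O
Why: C‑Acylation at the nucleophilic α‑carbon of the vinylogous amide (Stork‑type enaminone acylation) and hydrolysis of the now doubly activated enamine release the auxiliary and the enolised triketone, and the quaternary centre has no α‑hydrogen and cannot epimerise.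

## Compound list

1 | diisopropyl squarate (3,4-diisopropoxycyclobut-3-ene-1,2-dione) | CC(C)OC1=C(OC(C)C)C(=O)C1=O | starting material
2 | 4-hydroxy-2,3-diisopropoxycyclobut-2-en-1-one (racemic) | CC(C)OC1=C(OC(C)C)C(O)C1=O | intermediate
3 | 3-isopropoxycyclobut-3-ene-1,2-dione | CC(C)OC1=CC(=O)C1=O | intermediate
4 | 2-(methoxymethyl)pyrrolidine (one enantiomer; hand of the auxiliary not drawn here or in the compounds that carry it) | COCC1CCCN1 | starting material
5 | 3-[2-(methoxymethyl)pyrrolidin-1-yl]cyclobut-3-ene-1,2-dione | COCC1CCCN1C2=CC(=O)C2=O | intermediate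
6 | 1-bromo-3-methylbut-2-ene (prenyl bromide) | CC(C)=CCBr | starting material
7 | 5-methylhex-4-en-1-yne | C#CCC=C(C)C | intermediate
8 | [(1E)-2,5-dimethylhexa-1,4-dien-1-yl]dimethylaluminium | C[Al](C)/C=C(\C)CC=C(C)C | intermediate
9 | (1E)-1-iodo-2,5-dimethylhexa-1,4-diene | I/C=C(\C)CC=C(C)C | intermediate
10 | [(1E)-2,5-dimethylhexa-1,4-dien-1-yl]lithium | [Li]/C=C(\C)CC=C(C)C | intermediate
11 | 4-[(1E)-2,5-dimethylhexa-1,4-dien-1-yl]-4-hydroxy-3-[2-(methoxymethyl)pyrrolidin-1-yl]cyclobut-2-en-1-one (both C4 epimers) | COCC1CCCN1C2=CC(=O)C2(O)/C=C(\C)CC=C(C)C | intermediate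
12 | 3-methylbut-2-enal | CC(C)=CC=O | starting material
13 | (3Z,5E)-4-hydroxy-3-[2-(methoxymethyl)pyrrolidin-1-yl]-6,9-dimethyldeca-1,3,5,8-tetraen-1-one | O=C=C/C(N1CCCC1COC)=C(/O)\C=C(/C)CC=C(C)C | intermediate
14 | (5S)-2-[2-(methoxymethyl)pyrrolidin-1-yl]-5-methyl-5-(3-methylbut-2-en-1-yl)cyclohex-2-ene-1,4-dione (formed together with its 5R epimer) | CC(C)=CC[C@]1(C)C(=O)C=C(N2CCCC2COC)C(=O)C1 | intermediate
15 | (5S,6Z)-2-[2-(methoxymethyl)pyrrolidin-1-yl]-5-methyl-5-(3-methylbut-2-en-1-yl)-6-(3-methylbut-2-en-1-ylidene)cyclohex-2-ene-1,4-dione (formed together with its 5R epimer) | CC(C)=CC[C@]1(C)C(=O)C=C(N2CCCC2COC)C(=O)/C1=C\C=C(C)C | intermediate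
16 | (5S)-8-[2-(methoxymethyl)pyrrolidin-1-yl]-2,2,5-trimethyl-5-(3-methylbut-2-en-1-yl)-2H-chromen-6(5H)-one | CC(C)=CC[C@]1(C)C(=O)C=C(N3CCCC3COC)C2=C1C=CC(C)(C)O2 | intermediate
17 | 3-phenylpropanoyl chloride | O=C(Cl)CCc1ccccc1 | starting material
18 | (5S)-8-[2-(methoxymethyl)pyrrolidin-1-yl]-2,2,5-trimethyl-5-(3-methylbut-2-en-1-yl)-7-(3-phenylpropanoyl)-2H-chromen-6(5H)-one | CC(C)=CC[C@]1(C)C(=O)C(C(=O)CCc4ccccc4)=C(N3CCCC3COC)C2=C1C=CC(C)(C)O2 | intermediate
19 | (5S)-8-hydroxy-2,2,5-trimethyl-5-(3-methylbut-2-en-1-yl)-7-(3-phenylpropanoyl)-2H-chromen-6(5H)-one (CNP0120278.1) | CC(C)=CC[C@]1(C)C(=O)C(C(=O)CCc2ccccc2)=C(O)C2=C1C=CC(C)(C)O2 | target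

## Step count and risk

Total step count: 7.
Longest linear sequence: 5 steps (6 → 7 → 9 → 11 → 16 → 19; equally 1 → 3 → 5 → 11 → 16 → 19).

Steps most likely to fail:

Step 5. The amino‑substituted dione 5 is a less electrophilic and less precedented acceptor than its alkoxy analogues, so the addition may be slow or go to the wrong carbonyl. The fallback sets out from 3 and 9 and comes back at 11. Alkenyllithium 10 (made from 9 as before) is added to the alkoxy dione 3, for which this regiochemistry is established, to give 4-[(1E)-2,5-dimethylhexa-1,4-dien-1-yl]-4-hydroxy-3-isopropoxycyclobut-2-en-1-one F1. The amine 4 is then introduced by aminolysis of the vinylogous ester of F1 (CH2Cl2, rt), which gives 11.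

Step 6. The templated condensation of the enal with the ring‑expanded dienol may lose to simple ketonisation, or the enaminone α‑carbon may intercept the aldehyde. The fallback sets out from 11 and comes back at 16. Compound 11 is heated alone (p‑xylene, 138 °C) and the ring‑expanded dione 14 is isolated; the C5 epimers can already be separated here. Its only enolisable position is deprotonated (LiN(SiMe3)2, THF, −78 °C) and the enolate is added to 12 to give the aldol (5S)-6-(1-hydroxy-3-methylbut-2-en-1-yl)-2-[2-(methoxymethyl)pyrrolidin-1-yl]-5-methyl-5-(3-methylbut-2-en-1-yl)cyclohex-2-ene-1,4-dione F2. TsOH (cat.) in benzene at 60 °C dehydrates F2 to oxatriene 15, which electrocyclises to 16.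

Step 7. C‑Acylation of the hindered, cross‑conjugated enaminone may be slow or stop at O‑acylation. The fallback sets out from 16 and comes back at 19. Aqueous NaOH in EtOH (60 °C) hydrolyses the vinylogous amide to (5S)-8-hydroxy-2,2,5-trimethyl-5-(3-methylbut-2-en-1-yl)-2H-chromen-6(5H)-one F3. Treatment with 17 and Et3N gives the enol ester (5S)-2,2,5-trimethyl-5-(3-methylbut-2-en-1-yl)-6-oxo-5,6-dihydro-2H-chromen-8-yl 3-phenylpropanoate F4. DMAP (cat.) in toluene at 80 °C then effects the O‑to‑C acyl shift to 19.

## Further compounds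

F1 | step 5 | 4-[(1E)-2,5-dimethylhexa-1,4-dien-1-yl]-4-hydroxy-3-isopropoxycyclobut-2-en-1-one (racemic) | CC(C)OC1=CC(=O)C1(O)/C=C(\C)CC=C(C)C
F2 | step 6 | (5S)-6-(1-hydroxy-3-methylbut-2-en-1-yl)-2-[2-(methoxymethyl)pyrrolidin-1-yl]-5-methyl-5-(3-methylbut-2-en-1-yl)cyclohex-2-ene-1,4-dione (mixture at the two new centres) | CC(C)=CC[C@]1(C)C(=O)C=C(N2CCCC2COC)C(=O)C1C(O)C=C(C)C
F3 | step 7 | (5S)-8-hydroxy-2,2,5-trimethyl-5-(3-methylbut-2-en-1-yl)-2H-chromen-6(5H)-one | CC(C)=CC[C@]1(C)C(=O)C=C(O)C2=C1C=CC(C)(C)O2
F4 | step 7 | (5S)-2,2,5-trimethyl-5-(3-methylbut-2-en-1-yl)-6-oxo-5,6-dihydro-2H-chromen-8-yl 3-phenylpropanoate | CC(C)=CC[C@]1(C)C(=O)C=C(OC(=O)CCc3ccccc3)C2=C1C=CC(C)(C)O2
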